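## Analysis of the target

The target 27 is a resveratrol trimer. Its core is a 2,3-dihydro-1-benzofuran (O1, C2, C3, C3a, C4–C7, C7a) with a 4-hydroxyphenyl group on C2, a 3,5-dihydroxyphenyl group on C3 and a hydroxyl on C6. C4 carries a fully substituted oxolane (O1', C2'–C5') bound through C3'. The oxolane has 4-hydroxyphenyl groups on C2' and C5' and a second 3,5-dihydroxyphenyl group on C4'.

There are six stereocentres. C2 and C3 are trans (2S,3S). In the oxolane (2'R,3'R,4'S,5'R) the substituents on C2', C3' and C4' lie on one face and the C5' aryl group on the other, so 2',3' and 3',4' are cis and 4',5' is trans. This contiguous cis triad is crowded and is not the thermodynamically preferred arrangement. The two stereochemical domains meet only at the single bond C4–C3', so no ring relates them.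

Sensitive features are the eight free phenols (air oxidation) and three benzylic C–O bonds, each para to an oxygenated aryl group (C2–O1, C2'–O1', C5'–O1'). These bonds are open to acid ionisation and to hydrogenolysis. The main difficulties are telling apart two identical 3,5-dihydroxyphenyl rings and three 4-hydroxyphenyl rings, setting the cis triad, and linking the two domains.

The strategy rests on one feature. C2–C3 with its two aryl groups is a resveratrol unit fused onto a resorcinol ring through C3–C3a and O1–C2, the connectivity of ε-viniferin. The benzene ring of the benzofuran, with O1 and the C6 hydroxyl, is therefore simply the 3,5-dihydroxyphenyl substituent on C3' of a tetraaryl oxolane.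

## Retrosynthetic reasoning

**27 to 26.** The six phenols that take no part in the ring-forming step are cut back to benzyl ethers. Their removal is the last operation, so that only the two phenol systems needed for the coupling are ever free before it.

**26 to 19 and 24 (C3–C3a and O1–C2).** Cutting these two bonds removes the dihydrofuran ring and both of its stereocentres. It divides the molecule into the stilbene phenol 24 and the oxolane-bearing resorcinol 19. No other pair of cuts simplifies as much. The polarity also fits: oxidation of 24 places radical character on the olefinic carbon that becomes C3 and leaves a quinone methide carbon (in 25) that becomes C2. The forward reaction has to achieve cross-coupling rather than dimerisation of 24, bond formation at the resorcinol carbon next to the oxolane, trans ring closure, and a usable face selectivity at C3.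

**24 to 21 and 22; 21 to 20.** The olefin is cut to the benzylic phosphonate 21 and the silyl-protected aldehyde 22, because a stabilised phosphonate anion gives the E alkene reliably. 21 comes from the benzylic bromide 20.

**19 to 18.** The resorcinol ring on C3' must be told apart from the other 3,5-dioxygenated ring on C4'. It is carried as a bis(silyl ether) while all other phenols are benzyl ethers, so that fluoride frees exactly this ring.

**18 to 17 to 13 and 14 (C2'–H and C2'–aryl).** The 2',3'-cis relation is not the stable one. It is therefore made kinetically: the aryl group from 14 is added to the lactone carbonyl of 13 to give lactol 17, and a hydride is then delivered to the derived oxocarbenium ion from the face away from the aryl groups on C3' and C4'.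

**13 to 11 and 12 (C5'–aryl).** The C5' aryl bond is cut to an acetal carbon. Ionisation of the lactone acetal 11 and attack of arene 12 from the face away from the two cis aryl groups gives the 4',5'-trans relation, which is also the stable one at this centre.

**11 to 10 (C3'–H and C4'–H).** The 3',4'-cis relation is traced to syn addition of hydrogen to the tetrasubstituted butenolide 10. The acetal stereocentre with its menthyl group blocks one face, so this step also fixes the absolute configuration of the oxolane.

**10 to 5 and 9; 5 to 3 and 4; 9 to 7 to 6.** The two aryl–alkene bonds are cut to boron reagents 4 and 9 and the dibromide 3. The two bromides of 3 differ in reactivity, which allows two different aryl groups to be placed in a fixed order. Boronate 9 is traced through bromide 7 to the bromoresorcinol 6.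

**3 to 1 and 2.** The acetal is cut to mucobromic acid 1 and (−)-menthol 2. This supplies all four ring carbons of the oxolane in the right oxidation states and a separable stereocentre.

## Alternatives that were turned down

**Alternative 1:** The benzene ring of the benzofuran would receive its two carbon substituents in one step. The aryne released from silyl triflate A1 inserts into the bond between the methylene and ketone carbons of β-keto ester A2 and gives the ortho-acyl arylacetate A3. The ketone carbon is the future C3 and the ester-bearing methylene the future C3'.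
- For: aryne acyl-alkylation is established chemistry. The alkoxy group beside the aryne bond directs the nucleophile to the distal carbon, so the substitution pattern around C3a and C4, with oxygen at C7a and C6, is secure. On this regiochemical point it is stronger than the chosen route.
- Against: the step closes no ring and sets no stereocentre. The hindered diaryl ketone must still become the C3 stereocentre and be joined to C2 and O1. The acetate carbon must be grown into a tetraaryl oxolane with three more aryl groups and the cis triad, next to existing stereocentres that give little control.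
- Comparison: the chosen strategy is far more convergent. It forms one ring, two bonds and two stereocentres in the last skeletal step, and it builds the oxolane on a free-standing lactone under auxiliary control.

**Alternative 2:** The phenol ring would not exist until late. The enolate of trans-lactone A4 adds to enone A5 (C3a–C4), the resulting methyl ketone enolate attacks the lactone carbonyl (C7–C7a), and the alkoxide released from C2 closes back onto C7a. This gives the bicyclic vinylogous ester A6, which must later be dehydrogenated to the phenol. The acetal carbon on C4 would be the anchor for the oxolane.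
- For: the trans C2/C3 pair and its absolute configuration come from a simple lactone, so these centres are not left to a weakly biased coupling. The ring fusion is regiochemically unambiguous. On both points it is stronger than the chosen route.
- Against: the cascade needs three events in order on a hindered lactone, with retro-Michael and double Michael pathways as competitors. Aromatisation of A6 must spare the C3a–H neighbourhood and the labile C2–O1 bond. The whole oxolane, with four stereocentres and three aryl groups, must then be grown from one aldehyde carbon ortho to the C3 substituent.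
- Comparison: the chosen strategy is much shorter and confines the uncertain chemistry to one late step.

**Alternative 3:** The oxolane would be closed near the end. The rhodium carbene from diazo ketone A7, which already contains the complete dihydrobenzofuran, adds to the protected stilbene A8. This forms C3'–C4' and O1'–C5' and gives dihydrofuran A9, whose C2'=C3' enol ether is then hydrogenated.
- For: the formal [3+2] has matched polarity, since the cationic centre develops at C5' next to the 4-benzyloxyphenyl group. The E alkene should give the 4',5'-trans relation. Hydrogenation anti to the C4' aryl group would give the cis triad and could be merged with the final debenzylation. A chiral rhodium carboxylate could control absolute configuration, which is stronger than the undirected face selectivity at C3 in the chosen route.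
- Against: A7 presupposes the dihydrobenzofuran, so the ε-viniferin-type annulation must be solved earlier and on a more functionalised substrate. trans-1,2-Diaryl alkenes are poor partners for donor/acceptor carbenes, and Wolff rearrangement and insertion into the many benzylic C–H bonds compete. Hydrogenation of an enol ether flanked by four aryl groups is demanding.
- Comparison: the chosen strategy makes the oxolane from inexpensive materials under auxiliary control and places its single speculative step last.

Key step: step 13

Assumption: the 5S acetal epimer of 3 can be separated from its 5R epimer by crystallisation or chromatography. It is the epimer needed so that hydrogen addition anti to the menthyloxy group gives the (3R,4S) lactone.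

## Route

Step 1
Reactants: 1 mucobromic acid (3,4-dibromo-5-hydroxyfuran-2(5H)-one); 2 (−)-menthol [(1R,2S,5R)-2-isopropyl-5-methylcyclohexan-1-ol]
Product: 3 (5S)-3,4-dibromo-5-{[(1R,2S,5R)-2-isopropyl-5-methylcyclohexyl]oxy}furan-2(5H)-one
Conditions: p-TsOH·H2O (5 mol %), toluene, reflux, azeotropic removal of H2O; crystallisation (hexane)
Reagents that add atoms: none
Why: Acid-catalysed acetalisation of the cyclic hemiacetal (pseudo-acid) with the alcohol; C5 should form as both epimers, which are diastereomers through the menthyl group, and the 5S epimer is to be isolated by crystallisation while the remainder is re-equilibrated with acid and recycled.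

Step 2
Reactants: 3; 4 [3,5-bis(benzyloxy)phenyl]boronic acid
Product: 5 (5S)-4-[3,5-bis(benzyloxy)phenyl]-3-bromo-5-{[(1R,2S,5R)-2-isopropyl-5-methylcyclohexyl]oxy}furan-2(5H)-one
Conditions: PdCl2(PPh3)2 (5 mol %), KF (3 equiv), toluene–H2O, rt to 40 °C
Reagents that add atoms: none
Why: Suzuki–Miyaura coupling; the C4–Br bond is β to the carbonyl (a vinylogous acyl bromide) and should add to zerovalent palladium much faster than the α C3–Br bond, so one equivalent of 4 arylates C4 only, and the mild fluoride base should leave the acetal and its C5 configuration untouched.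

Step 3
Reactants: 6 5-bromobenzene-1,3-diol
Product: 7 1-bromo-3,5-bis(triisopropylsilyloxy)benzene
Conditions: TIPSCl (2.3 equiv), imidazole, DMF, rt
Reagents that add atoms: triisopropylsilyl chloride, CC(C)[Si](Cl)(C(C)C)C(C)C
Why: Standard silylation of phenols; the bulky triisopropylsilyl ethers are chosen because they survive aqueous base, Lewis acids and organometallic reagents and later shield this ring against electrophiles.

Step 4
Reactants: 7
Product: 9 2-[3,5-bis(triisopropylsilyloxy)phenyl]-4,4,5,5-tetramethyl-1,3,2-dioxaborolane, via aryllithium 8 (not isolated)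
Conditions: n-BuLi, THF, −78 °C; then 2-isopropoxy-4,4,5,5-tetramethyl-1,3,2-dioxaborolane, −78 °C to rt; H2O
Reagents that add atoms: 2-isopropoxy-4,4,5,5-tetramethyl-1,3,2-dioxaborolane, CC(C)OB1OC(C)(C)C(C)(C)O1
Why: Bromine–lithium exchange followed by trapping of the aryllithium with a borate ester; the silyl ethers tolerate the cold organolithium.

Step 5
Reactants: 5; 9
Product: 10 (5S)-4-[3,5-bis(benzyloxy)phenyl]-3-[3,5-bis(triisopropylsilyloxy)phenyl]-5-{[(1R,2S,5R)-2-isopropyl-5-methylcyclohexyl]oxy}furan-2(5H)-one
Conditions: Pd(OAc)2 (5 mol %), SPhos (10 mol %), K3PO4, toluene–H2O (10:1), 70 °C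
Reagents that add atoms: none
Why: Second Suzuki–Miyaura coupling at the remaining α-bromo enoate position, for which an electron-rich biaryl phosphine is used because the alkene becomes tetrasubstituted; should C5 epimerise partly under the base, the menthyl group keeps the epimers separable by crystallisation.

Step 6
Reactants: 10
Product: 11 (3R,4S,5S)-4-[3,5-bis(benzyloxy)phenyl]-3-[3,5-bis(triisopropylsilyloxy)phenyl]-5-{[(1R,2S,5R)-2-isopropyl-5-methylcyclohexyl]oxy}oxolan-2-one (all-cis)
Conditions: H2 (4 atm), PtO2 (10 mol %), EtOAc, rt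
Reagents that add atoms: none
Why: Heterogeneous syn hydrogenation of the butenolide; the menthyloxy group on C5 blocks one face, so both hydrogens should add anti to it and the two aryl groups end cis to each other and to the acetal substituent (3R,4S), while platinum, unlike palladium, has little activity for hydrogenolysis of aryl benzyl ethers.

Step 7
Reactants: 11; 12 benzyl phenyl ether
Product: 13 (3R,4S,5R)-4-[3,5-bis(benzyloxy)phenyl]-5-[4-(benzyloxy)phenyl]-3-[3,5-bis(triisopropylsilyloxy)phenyl]oxolan-2-one (3,4-cis, 4,5-trans)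
Conditions: 12 (10 equiv), BF3·OEt2 (2 equiv), CH2Cl2, −30 to 0 °C
Reagents that add atoms: none
Why: Friedel–Crafts arylation of a lactone acetal (pseudo-ester) through its acyloxocarbenium ion; the arene should react para to its ether oxygen and from the face away from the two cis aryl groups on C3 and C4, giving the 4,5-trans lactone, which is also the stable epimer at this benzylic centre, and the bulky silyl ethers keep the ring on C3 from acting as an internal nucleophile.

Step 8
Reactants: 13; 14 1-(benzyloxy)-4-bromobenzene
Product: 17 (3R,4S,5R)-2,5-bis[4-(benzyloxy)phenyl]-4-[3,5-bis(benzyloxy)phenyl]-3-[3,5-bis(triisopropylsilyloxy)phenyl]oxolan-2-ol (mixture at C2), via aryllithium 15 (not isolated), via arylcerium dichloride 16 (not isolated)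
Conditions: 14, n-BuLi, THF, −78 °C; CeCl3 (anhydrous), −78 °C; then 13, −78 °C; H2O
Reagents that add atoms: none
Why: 1,2-Addition of an organocerium reagent to a lactone; the weakly basic cerium reagent should add to the carbonyl group without removing the acidic α-aryl proton on C3, and the tetrahedral adduct is stable at −78 °C, so a single addition gives the lactol, whose C2 configuration is immaterial.

Step 9
Reactants: 17
Product: 18 (2R,3R,4S,5R)-2,5-bis[4-(benzyloxy)phenyl]-4-[3,5-bis(benzyloxy)phenyl]-3-[3,5-bis(triisopropylsilyloxy)phenyl]oxolane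
Conditions: Et3SiH (5 equiv), BF3·OEt2 (2 equiv), CH2Cl2, −78 °C
Reagents that add atoms: none
Why: Ionic reduction of a cyclic hemiketal through its 2-aryl oxocarbenium ion; the silane should deliver hydride to the face away from the aryl groups on C3 and C4, so the aryl group on C2 ends cis to that on C3 (2R), and the low temperature is meant to suppress loss of the C3 proton and ionisation of the benzylic C5–O bond.

Step 10
Reactants: 18
Product: 19 5-{(2R,3R,4S,5R)-2,5-bis[4-(benzyloxy)phenyl]-4-[3,5-bis(benzyloxy)phenyl]oxolan-3-yl}benzene-1,3-diol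
Conditions: TBAF (2.5 equiv), AcOH (2.5 equiv), THF, 0 °C
Reagents that add atoms: none
Why: Fluoride cleavage of the two aryl silyl ethers; benzyl ethers and the ring C–O bonds are inert to fluoride, and the acetic acid buffer keeps the resorcinol from standing as an oxidisable phenolate.

Step 11
Reactants: 20 1,3-bis(benzyloxy)-5-(bromomethyl)benzene
Product: 21 diethyl [3,5-bis(benzyloxy)benzyl]phosphonate
Conditions: P(OEt)3 (neat), 130 °C
Reagents that add atoms: triethyl phosphite, CCOP(OCC)OCC
Why: Michaelis–Arbuzov reaction of a reactive benzylic bromide.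

Step 12
Reactants: 21; 22 4-[(tert-butyldimethylsilyl)oxy]benzaldehyde
Product: 24 (E)-4-[3,5-bis(benzyloxy)styryl]phenol, via silyl-protected stilbene 23 (not isolated)
Conditions: KOtBu (1.2 equiv), THF, 0 °C to rt; then TBAF (1.5 equiv), rt; AcOH
Reagents that add atoms: none
Why: Horner–Wadsworth–Emmons olefination of a stabilised benzylic phosphonate anion, which should give the E stilbene, followed by fluoride removal of the silyl ether in the same flask; the silyl ether avoids the poorly electrophilic phenolate of the free hydroxy aldehyde.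

Step 13
Reactants: 19; 24
Product: 26 (2S,3S)-3-[3,5-bis(benzyloxy)phenyl]-4-{(2R,3R,4S,5R)-2,5-bis[4-(benzyloxy)phenyl]-4-[3,5-bis(benzyloxy)phenyl]oxolan-3-yl}-2-(4-hydroxyphenyl)-2,3-dihydro-1-benzofuran-6-ol, via quinone methide 25 (not isolated)
Conditions: Ag2O (1.5 equiv), CH2Cl2–acetone (2:1), rt, dark, argon; 24 (2 equiv) added over 8 h
Reagents that add atoms: none
Why: Proposed new method: Ag2O, an oxidant of monovalent silver, should take one electron and a proton from the 4-hydroxystilbene 24 and give a phenoxyl radical whose spin is shared by the olefinic carbon that carries the bis(benzyloxy)phenyl ring; this carbon bonds to the ring carbon of 19 that lies between the oxolane-bearing carbon and one hydroxyl and para to the other (C3–C3a), by coupling with the resorcinol-derived radical or by addition to the electron-rich ring and a second one-electron oxidation, and tautomerisation of the ring leaves p-quinone methide 25. The phenol oxygen next to the new bond then adds to the quinone methide carbon in a 5-exo-trig conjugate addition (O1–C2), which closes the dihydrofuran ring and restores the 4-hydroxyphenyl group. The closest known reaction type is the oxidative dehydrodimerisation of 4-hydroxystilbenes and propenylphenols to 2-aryl-2,3-dihydrobenzofurans with silver or iron oxidants or peroxidases; what has not been shown is the selective cross-coupling of such a radical with a separate resorcinol. C3 is set in the C–C bond formation, where only the neighbouring oxolane stereocentre C3' distinguishes the two faces of the planar radical, so 26 should form together with the isomer of opposite configuration at C2 and C3 and is to be separated from it by chromatography. C2 is set in the ring closure, trans to the aryl group on C3, because this addition is reversible through 25 and the trans isomer is the more stable. Cross-coupling needs the stilbene radical to meet 19 before it meets a second radical, which slow addition of 24 to 19 and the oxidant is meant to secure, and the benzyl ethers leave no other phenol that could be oxidised. Bond formation at the crowded carbon next to the oxolane, and not at the carbon between the two hydroxyls, rests only on the electronic preference of resorcinols for the position ortho to one and para to the other hydroxyl, and is the least secured selectivity of the step.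

Step 14
Reactants: 26
Product: 27 (2S,3S)-3-(3,5-dihydroxyphenyl)-4-[(2R,3R,4S,5R)-4-(3,5-dihydroxyphenyl)-2,5-bis(4-hydroxyphenyl)oxolan-3-yl]-2-(4-hydroxyphenyl)-2,3-dihydro-1-benzofuran-6-ol
Conditions: H2 (1 atm), 10% Pd/C, NaHCO3, EtOAc–MeOH (1:1), rt
Reagents that add atoms: none
Why: Hydrogenolysis of six aryl benzyl ethers, which cleave much faster than the benzylic C–O bonds of the two oxygen rings; the solid buffer removes traces of acid that would promote ring hydrogenolysis, and no stereocentre is touched.

## Compound list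

1 | mucobromic acid (3,4-dibromo-5-hydroxyfuran-2(5H)-one) | OC1OC(=O)C(Br)=C1Br | starting material
2 | (−)-menthol | CC(C)[C@@H]1CC[C@@H](C)C[C@H]1O | starting material
3 | (5S)-3,4-dibromo-5-{[(1R,2S,5R)-2-isopropyl-5-methylcyclohexyl]oxy}furan-2(5H)-one | CC(C)[C@@H]1CC[C@@H](C)C[C@H]1O[C@H]2OC(=O)C(Br)=C2Br | intermediate
4 | [3,5-bis(benzyloxy)phenyl]boronic acid | OB(O)c1cc(OCc2ccccc2)cc(OCc2ccccc2)c1 | starting material
5 | (5S)-4-[3,5-bis(benzyloxy)phenyl]-3-bromo-5-(menthyloxy)furan-2(5H)-one | CC(C)[C@@H]1CC[C@@H](C)C[C@H]1O[C@H]2OC(=O)C(Br)=C2c3cc(OCc4ccccc4)cc(OCc4ccccc4)c3 | intermediate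
6 | 5-bromobenzene-1,3-diol | Oc1cc(O)cc(Br)c1 | starting material
7 | 1-bromo-3,5-bis(triisopropylsilyloxy)benzene | CC(C)[Si](C(C)C)(C(C)C)Oc1cc(Br)cc(O[Si](C(C)C)(C(C)C)C(C)C)c1 | intermediate
8 | [3,5-bis(triisopropylsilyloxy)phenyl]lithium | [Li]c1cc(O[Si](C(C)C)(C(C)C)C(C)C)cc(O[Si](C(C)C)(C(C)C)C(C)C)c1 | intermediate
9 | 2-[3,5-bis(triisopropylsilyloxy)phenyl]-4,4,5,5-tetramethyl-1,3,2-dioxaborolane | CC(C)[Si](C(C)C)(C(C)C)Oc1cc(O[Si](C(C)C)(C(C)C)C(C)C)cc(c1)B2OC(C)(C)C(C)(C)O2 | intermediate
10 | (5S)-4-[3,5-bis(benzyloxy)phenyl]-3-[3,5-bis(triisopropylsilyloxy)phenyl]-5-(menthyloxy)furan-2(5H)-one | CC(C)[C@@H]1CC[C@@H](C)C[C@H]1O[C@H]2OC(=O)C(c3cc(O[Si](C(C)C)(C(C)C)C(C)C)cc(O[Si](C(C)C)(C(C)C)C(C)C)c3)=C2c5cc(OCc6ccccc6)cc(OCc6ccccc6)c5 | intermediate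
11 | (3R,4S,5S)-4-[3,5-bis(benzyloxy)phenyl]-3-[3,5-bis(triisopropylsilyloxy)phenyl]-5-(menthyloxy)oxolan-2-one | CC(C)[C@@H]1CC[C@@H](C)C[C@H]1O[C@H]2OC(=O)[C@@H](c3cc(O[Si](C(C)C)(C(C)C)C(C)C)cc(O[Si](C(C)C)(C(C)C)C(C)C)c3)[C@H]2c5cc(OCc6ccccc6)cc(OCc6ccccc6)c5 | intermediate
12 | benzyl phenyl ether | c1ccc(cc1)OCc1ccccc1 | starting material
13 | (3R,4S,5R)-4-[3,5-bis(benzyloxy)phenyl]-5-[4-(benzyloxy)phenyl]-3-[3,5-bis(triisopropylsilyloxy)phenyl]oxolan-2-one | CC(C)[Si](C(C)C)(C(C)C)Oc1cc(O[Si](C(C)C)(C(C)C)C(C)C)cc(c1)[C@H]2[C@@H](c3cc(OCc4ccccc4)cc(OCc4ccccc4)c3)[C@H](c5ccc(OCc6ccccc6)cc5)OC2=O | intermediate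
14 | 1-(benzyloxy)-4-bromobenzene | Brc1ccc(OCc2ccccc2)cc1 | starting material
15 | [4-(benzyloxy)phenyl]lithium | [Li]c1ccc(OCc2ccccc2)cc1 | intermediate
16 | [4-(benzyloxy)phenyl]cerium dichloride | Cl[Ce](Cl)c1ccc(OCc2ccccc2)cc1 | intermediate
17 | (3R,4S,5R)-2,5-bis[4-(benzyloxy)phenyl]-4-[3,5-bis(benzyloxy)phenyl]-3-[3,5-bis(triisopropylsilyloxy)phenyl]oxolan-2-ol (mixture at C2) | CC(C)[Si](C(C)C)(C(C)C)Oc1cc(O[Si](C(C)C)(C(C)C)C(C)C)cc(c1)[C@H]2[C@@H](c3cc(OCc4ccccc4)cc(OCc4ccccc4)c3)[C@H](c5ccc(OCc6ccccc6)cc5)OC2(O)c7ccc(OCc8ccccc8)cc7 | intermediate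
18 | (2R,3R,4S,5R)-2,5-bis[4-(benzyloxy)phenyl]-4-[3,5-bis(benzyloxy)phenyl]-3-[3,5-bis(triisopropylsilyloxy)phenyl]oxolane | CC(C)[Si](C(C)C)(C(C)C)Oc1cc(O[Si](C(C)C)(C(C)C)C(C)C)cc(c1)[C@H]2[C@@H](c3cc(OCc4ccccc4)cc(OCc4ccccc4)c3)[C@H](c5ccc(OCc6ccccc6)cc5)O[C@H]2c7ccc(OCc8ccccc8)cc7 | intermediate
19 | 5-{(2R,3R,4S,5R)-2,5-bis[4-(benzyloxy)phenyl]-4-[3,5-bis(benzyloxy)phenyl]oxolan-3-yl}benzene-1,3-diol | Oc1cc(O)cc(c1)[C@H]2[C@@H](c3cc(OCc4ccccc4)cc(OCc4ccccc4)c3)[C@H](c5ccc(OCc6ccccc6)cc5)O[C@H]2c7ccc(OCc8ccccc8)cc7 | intermediate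
20 | 1,3-bis(benzyloxy)-5-(bromomethyl)benzene | BrCc1cc(OCc2ccccc2)cc(OCc2ccccc2)c1 | starting material
21 | diethyl [3,5-bis(benzyloxy)benzyl]phosphonate | CCOP(=O)(OCC)Cc1cc(OCc2ccccc2)cc(OCc2ccccc2)c1 | intermediate
22 | 4-[(tert-butyldimethylsilyl)oxy]benzaldehyde | CC(C)(C)[Si](C)(C)Oc1ccc(C=O)cc1 | starting material
23 | (E)-tert-butyl{4-[3,5-bis(benzyloxy)styryl]phenoxy}dimethylsilane | CC(C)(C)[Si](C)(C)Oc1ccc(/C=C/c2cc(OCc3ccccc3)cc(OCc3ccccc3)c2)cc1 | intermediate
24 | (E)-4-[3,5-bis(benzyloxy)styryl]phenol | Oc1ccc(/C=C/c2cc(OCc3ccccc3)cc(OCc3ccccc3)c2)cc1 | intermediate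
25 | 4-{(2S)-2-[3,5-bis(benzyloxy)phenyl]-2-[2,4-dihydroxy-6-(tetraaryloxolan-3-yl)phenyl]ethylidene}cyclohexa-2,5-dien-1-one (p-quinone methide; oxolane as in 19) | O=C1C=CC(=C[C@@H](c2cc(OCc3ccccc3)cc(OCc3ccccc3)c2)c2c(O)cc(O)cc2[C@H]2[C@@H](c3cc(OCc4ccccc4)cc(OCc4ccccc4)c3)[C@H](c3ccc(OCc4ccccc4)cc3)O[C@H]2c2ccc(OCc3ccccc3)cc2)C=C1 | intermediate
26 | (2S,3S)-3-[3,5-bis(benzyloxy)phenyl]-4-{(2R,3R,4S,5R)-2,5-bis[4-(benzyloxy)phenyl]-4-[3,5-bis(benzyloxy)phenyl]oxolan-3-yl}-2-(4-hydroxyphenyl)-2,3-dihydro-1-benzofuran-6-ol | Oc1ccc([C@H]2Oc3cc(O)cc([C@H]4[C@@H](c5cc(OCc6ccccc6)cc(OCc6ccccc6)c5)[C@H](c5ccc(OCc6ccccc6)cc5)O[C@H]4c4ccc(OCc6ccccc6)cc4)c3[C@@H]2c2cc(OCc6ccccc6)cc(OCc6ccccc6)c2)cc1 | intermediate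
27 | (2S,3S)-3-(3,5-dihydroxyphenyl)-4-[(2R,3R,4S,5R)-4-(3,5-dihydroxyphenyl)-2,5-bis(4-hydroxyphenyl)oxolan-3-yl]-2-(4-hydroxyphenyl)-2,3-dihydro-1-benzofuran-6-ol | Oc1ccc([C@H]2Oc3cc(O)cc([C@H]4[C@@H](c5cc(O)cc(O)c5)[C@H](c5ccc(O)cc5)O[C@H]4c4ccc(O)cc4)c3[C@@H]2c2cc(O)cc(O)c2)cc1 | target

## Step count and least certain steps

Total step count: 14. Longest linear sequence: 10 steps (steps 1, 2, 5, 6, 7, 8, 9, 10, 13, 14).

**Step 13 (key step).** The most likely failure is that the stilbene radical dimerises with itself to dihydrobenzofuran-type dimers faster than it reacts with the hindered resorcinol. Next in likelihood are bond formation at the ring carbon between the two hydroxyls, a poor face selectivity at C3, and further oxidation of the free 4-hydroxyphenyl group of the product.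

Fallback, from 19 to 27, using known ionic chemistry for the same two bonds. Palladium-catalysed α-arylation of commercial 1-[3,5-bis(benzyloxy)phenyl]ethanone with bromide 14 (Pd2(dba)3, Xantphos, NaOtBu) would give the deoxybenzoin F1, and CuBr2 its α-bromo ketone F2. Alkylation of one hydroxyl of 19 with F2 (K2CO3, acetone) gives the aryloxy ketone F3. Cyclodehydration with Bi(OTf)3 onto the ring carbon ortho to the ether oxygen and para to the free hydroxyl gives the 2,3-diarylbenzofuran F4, forming C3–C3a. Hydrogenation over 10% Pd/C adds hydrogen cis across C2–C3 and removes all seven benzyl groups, giving the 2,3-cis octaphenol F5. Epimerisation at C2 under mild base (K2CO3, MeOH, argon), by reversible opening to the p-quinone methide, which only the aryl ether bond at C2 allows, should lead to 27. This sequence is longer and leaves the face selectivity of the hydrogenation to the substrate.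

**Step 7.** Three processes may interfere. The electron-rich bis(benzyloxy)phenyl ring of a second lactone molecule may be arylated in place of the excess arene 12. The new benzylic C5–O bond may ionise again and take up a second arene with ring opening. The cation may lose the C4 proton, which would erode the 3,4-cis relation.

Fallback, from 11 to 13. Hydrolysis of the acetal (aqueous HCl, THF) gives the lactol F6, which reacts through its open aldehyde form with two equivalents of the weakly basic arylcerium reagent 16 to give the hydroxy acid F7. Lactonisation with catalytic p-TsOH in toluene, under which the benzylic C5 centre equilibrates to the trans lactone, returns to 13.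

**Step 6.** The tetrasubstituted, doubly arylated alkene may reduce only slowly on platinum, and partial hydrogenolysis of the benzyl ethers or saturation of an arene may set in first.

Fallback, from 10 to 11. Hydrogenation over 10% Pd/C under pressure reduces the alkene with the same face selectivity and knowingly removes both benzyl groups, giving the resorcinol lactone F8. Base-free Mitsunobu etherification with benzyl alcohol (PPh3, DIAD), which spares the epimerisable C3 centre, then restores the benzyl ethers and returns to 11.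

**Step 9.** The 2-aryl oxocarbenium ion may lose the C3 proton to form the enol ether and so scramble C3, or hydride delivery may be insufficiently face-selective at C2.

Fallback, from 17 to 18. Deliberate dehydration of 17 (pyridinium p-toluenesulfonate, toluene, heat) gives the dihydrofuran F9. Its hydrogenation over PtO2 from the face away from the C4 aryl group sets C2 and C3 together by syn addition and returns to 18.

**Step 14.** After debenzylation the three benzylic C–O bonds of the rings, now para to free hydroxyls, may be hydrogenolysed.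

Fallback, from 26 to 27. Non-reductive cleavage of the six benzyl ethers with BCl3 and pentamethylbenzene as cation scavenger at −78 °C, with short contact time, so that no hydrogenolysis of ring bonds is possible. It makes no new compound (F0).

## Further compounds

F1 | step 13 | 2-[4-(benzyloxy)phenyl]-1-[3,5-bis(benzyloxy)phenyl]ethan-1-one | O=C(Cc1ccc(OCc2ccccc2)cc1)c1cc(OCc2ccccc2)cc(OCc2ccccc2)c1
F2 | step 13 | 2-bromo-2-[4-(benzyloxy)phenyl]-1-[3,5-bis(benzyloxy)phenyl]ethan-1-one | O=C(C(Br)c1ccc(OCc2ccccc2)cc1)c1cc(OCc2ccccc2)cc(OCc2ccccc2)c1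
F3 | step 13 | 2-[4-(benzyloxy)phenyl]-1-[3,5-bis(benzyloxy)phenyl]-2-{3-hydroxy-5-[(2R,3R,4S,5R)-2,5-bis[4-(benzyloxy)phenyl]-4-[3,5-bis(benzyloxy)phenyl]oxolan-3-yl]phenoxy}ethan-1-one (mixture at the ether carbon) | O=C(C(Oc1cc(O)cc(c1)[C@H]2[C@@H](c3cc(OCc4ccccc4)cc(OCc4ccccc4)c3)[C@H](c5ccc(OCc6ccccc6)cc5)O[C@H]2c7ccc(OCc8ccccc8)cc7)c1ccc(OCc2ccccc2)cc1)c1cc(OCc2ccccc2)cc(OCc2ccccc2)c1
F4 | step 13 | 2-[4-(benzyloxy)phenyl]-3-[3,5-bis(benzyloxy)phenyl]-4-{(2R,3R,4S,5R)-2,5-bis[4-(benzyloxy)phenyl]-4-[3,5-bis(benzyloxy)phenyl]oxolan-3-yl}-1-benzofuran-6-ol | Oc1cc2oc(c3ccc(OCc4ccccc4)cc3)c(c3cc(OCc4ccccc4)cc(OCc4ccccc4)c3)c2c(c1)[C@H]5[C@@H](c3cc(OCc4ccccc4)cc(OCc4ccccc4)c3)[C@H](c3ccc(OCc4ccccc4)cc3)O[C@H]5c3ccc(OCc4ccccc4)cc3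
F5 | step 13 | (2R,3S)-3-(3,5-dihydroxyphenyl)-4-[(2R,3R,4S,5R)-4-(3,5-dihydroxyphenyl)-2,5-bis(4-hydroxyphenyl)oxolan-3-yl]-2-(4-hydroxyphenyl)-2,3-dihydro-1-benzofuran-6-ol (2,3-cis) | Oc1ccc([C@@H]2Oc3cc(O)cc([C@H]4[C@@H](c5cc(O)cc(O)c5)[C@H](c5ccc(O)cc5)O[C@H]4c4ccc(O)cc4)c3[C@@H]2c2cc(O)cc(O)c2)cc1
F6 | step 7 | (3R,4S)-4-[3,5-bis(benzyloxy)phenyl]-5-hydroxy-3-[3,5-bis(triisopropylsilyloxy)phenyl]oxolan-2-one (mixture at C5) | CC(C)[Si](C(C)C)(C(C)C)Oc1cc(O[Si](C(C)C)(C(C)C)C(C)C)cc(c1)[C@H]2[C@@H](c3cc(OCc4ccccc4)cc(OCc4ccccc4)c3)C(O)OC2=O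
F7 | step 7 | (2R,3S)-3-[3,5-bis(benzyloxy)phenyl]-4-[4-(benzyloxy)phenyl]-4-hydroxy-2-[3,5-bis(triisopropylsilyloxy)phenyl]butanoic acid (mixture at C4) | CC(C)[Si](C(C)C)(C(C)C)Oc1cc(O[Si](C(C)C)(C(C)C)C(C)C)cc(c1)[C@H](C(O)=O)[C@@H](c3cc(OCc4ccccc4)cc(OCc4ccccc4)c3)C(O)c5ccc(OCc6ccccc6)cc5
F8 | step 6 | (3R,4S,5S)-4-(3,5-dihydroxyphenyl)-3-[3,5-bis(triisopropylsilyloxy)phenyl]-5-{[(1R,2S,5R)-2-isopropyl-5-methylcyclohexyl]oxy}oxolan-2-one | CC(C)[C@@H]1CC[C@@H](C)C[C@H]1O[C@H]2OC(=O)[C@@H](c3cc(O[Si](C(C)C)(C(C)C)C(C)C)cc(O[Si](C(C)C)(C(C)C)C(C)C)c3)[C@H]2c5cc(O)cc(O)c5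
F9 | step 9 | (4R,5R)-2,5-bis[4-(benzyloxy)phenyl]-4-[3,5-bis(benzyloxy)phenyl]-3-[3,5-bis(triisopropylsilyloxy)phenyl]-4,5-dihydrofuran | CC(C)[Si](C(C)C)(C(C)C)Oc1cc(O[Si](C(C)C)(C(C)C)C(C)C)cc(c1)C2=C(c3ccc(OCc4ccccc4)cc3)O[C@@H](c5ccc(OCc6ccccc6)cc5)[C@@H]2c7cc(OCc8ccccc8)cc(OCc8ccccc8)c7
F0 | step 14 | none | none
A1 | alternative 1 | 3,5-bis(benzyloxy)-2-(trimethylsilyl)phenyl trifluoromethanesulfonate | C[Si](C)(C)c1c(OCc2ccccc2)cc(OCc2ccccc2)cc1OS(=O)(=O)C(F)(F)F
A2 | alternative 1 | methyl 3-[3,5-bis(benzyloxy)phenyl]-3-oxopropanoate | COC(=O)CC(=O)c1cc(OCc2ccccc2)cc(OCc2ccccc2)c1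
A3 | alternative 1 | methyl 2-[3,5-bis(benzyloxy)-2-[3,5-bis(benzyloxy)benzoyl]phenyl]acetate | COC(=O)Cc1cc(OCc2ccccc2)cc(OCc2ccccc2)c1C(=O)c1cc(OCc2ccccc2)cc(OCc2ccccc2)c1
A4 | alternative 2 | (4R,5S)-5-[4-(benzyloxy)phenyl]-4-[3,5-bis(benzyloxy)phenyl]oxolan-2-one | O=C1C[C@H](c2cc(OCc3ccccc3)cc(OCc3ccccc3)c2)[C@@H](c2ccc(OCc3ccccc3)cc2)O1
A5 | alternative 2 | (E)-5,5-dimethoxypent-3-en-2-one | CC(=O)/C=C/C(OC)OC
A6 | alternative 2 | (2S,3R)-2-[4-(benzyloxy)phenyl]-3-[3,5-bis(benzyloxy)phenyl]-4-(dimethoxymethyl)-3,3a,4,5-tetrahydro-1-benzofuran-6(2H)-one (C3a and C4 unassigned) | c6ccccc6COc1ccc([C@H]2OC3=CC(=O)CC(C(OC)OC)C3[C@@H]2c2cc(OCc6ccccc6)cc(OCc6ccccc6)c2)cc1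
A7 | alternative 3 | 2-diazo-1-[4-(benzyloxy)phenyl]-2-{(2S,3S)-6-(benzyloxy)-2-[4-(benzyloxy)phenyl]-3-[3,5-bis(benzyloxy)phenyl]-2,3-dihydro-1-benzofuran-4-yl}ethan-1-one | c1ccccc1COc1ccc([C@H]2Oc3cc(OCc4ccccc4)cc(C(=[N+]=[N-])C(=O)c4ccc(OCc5ccccc5)cc4)c3[C@@H]2c2cc(OCc4ccccc4)cc(OCc4ccccc4)c2)cc1
A8 | alternative 3 | (E)-1,3-bis(benzyloxy)-5-[4-(benzyloxy)styryl]benzene | c1ccccc1COc1ccc(/C=C/c2cc(OCc3ccccc3)cc(OCc3ccccc3)c2)cc1
A9 | alternative 3 | 4',5'-trans-2,3,4,5-tetraaryl-4,5-dihydrofuran carrying the perbenzylated (2S,3S)-dihydrobenzofuran on C3' | c6ccccc6COc1ccc([C@H]2Oc3cc(OCc6ccccc6)cc(C4=C(c5ccc(OCc6ccccc6)cc5)O[C@@H](c5ccc(OCc6ccccc6)cc5)[C@@H]4c4cc(OCc6ccccc6)cc(OCc6ccccc6)c4)c3[C@@H]2c2cc(OCc6ccccc6)cc(OCc6ccccc6)c2)cc1
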